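All runs are simulated from invented constants, noise included.

Molar, not percent, is the unit for these runs: one first nucleophile makes one target.

| flask | substrate | first nucleophile | gas | remark | time |
|---|---|---|---|---|---|
| north-east | 0.25 M | 0.266 M | 29 mM (held) | run made earlier |  |
| south-east | 0.57 M | 0.266 M | 29 mM (held) | run made earlier |  |
| flask | 0.38 M | 0.266 M | 29 mM (held) |  | 20 h |

| run | time / h | target / % | other capture product / % |
|---|---|---|---|
| north-east | 1.33 | 83.5 | 17.4 |
| north-east | 4.00 | 82.7 | 16.9 |
| north-east | 6.00 | 82.3 | 17.6 |
| north-east | 10.0 | 81.7 | 17.2 |
| north-east | 15.0 | 82.0 | 17.8 |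
| north-east | 20.0 | 82.8 | 17.4 |
| north-east | 25.0 | 82.8 | 18.3 |
| south-east | 3.00 | 47.4 | 53.8 |
| south-east | 6.00 | 47.6 | 53.9 |
| south-east | 10.0 | 46.3 | 53.4 |
| south-east | 15.0 | 46.4 | 53.6 |
| south-east | 20.0 | 47.6 | 53.3 |
| south-east | 25.0 | 46.9 | 53.2 |

(scatter of a reading: 0.5 percentage points)

- ratio of target to other capture product at 25 s
- ratio of target to other capture product at 20 min
- ratio of target to other capture product at 20 h

- at the start none of second nucleophile is dissolved
- the earlier runs were read with a standard deviation of 0.5 percentage points
- what may be going on: second nucleophile + intermediate -> other capture product; first nucleophile + intermediate -> target; substrate -> intermediate; substrate <-> dormant form; gas <-> second nucleophile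

In the north-east run at 20.0 h, target reads 0.207 M, so 0.0590 M of the first nucleophile should remain, and other capture product reads 0.0435 M. If the two nucleophiles split the intermediate in proportion to their concentrations, with [second nucleophile] steady, then ln[first nucleophile] falls in step with other capture product. The slope, a selectivity factor read from that run, is 34.6 /M.

In the flask the first nucleophile is the limiting reagent, leaving an excess of 0.114 M substrate. Multiply the two and you have Λ, here 3.95, the number of e-folds the first nucleophile falls while the excess is captured. So 1.93% of the charge should survive, a small correction to the ceiling ratio 2.33, and my reckoning for 20 h is 2.19.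

Was one number enough? The south-east run has Λ of 10.5; its charges give a ceiling ratio of 0.875 and its readings at 20.0 h a ratio of 0.893, though that tests the ceiling, not the slope. Λ also holds no clock, and the second nucleophile starts undissolved, so I commit to nothing at 25 s or 20 min.

For the ratio at 25 s, 20 min and 20 h the forecast gave 12 (7 to 40), 4 (2.2 to 8) and 2.2 (2.1 to 2.35), noting “The runs do not resolve early rates.”

The simulation gives, in the same order, 17.3, 2.40 and 2.33.

    second nucleophile + intermediate → other capture product (k = 23.0 /M/s)
    first nucleophile + intermediate → target (k = 6.60 /M/s)
    substrate → intermediate (k = 0.0470 /s)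
    substrate ⇌ dormant form (K = 3.00, k = 0.00920 /s)
    gas ⇌ second nucleophile, rate k5*(csat - [second nucleophile]) (kL = 0.0220 /s)

The flask keeps 0.0215% of its charge of first nucleophile at 20.0 h, less than the 1.93% reckoned from Λ, and its ratio of 2.33 matches the ceiling of 2.33. A second flask with 0.11 M first nucleophile has Λ of 9.35, and its charges give 0.407, against 0.407 simulated. In the flask, half of the turnover to target up to 20 h is done by 0.185 min, sooner than the gas transfer time of 0.758 min, and at 20.0 h target holds 70.0% of the substrate charged.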